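Substrate left over at the end is what the next run has to shrink, and the choice to make is how much precatalyst to charge.

| flask | substrate | reagent | precatalyst | time |
|---|---|---|---|---|
| north-west | 0.30 M | 0.950 equiv | 2 mol% | 4.0 h |
| north-east | 0.30 M | 0.950 equiv | 2.6 mol% | 4.0 h |
| south | 0.30 M | 0.950 equiv | 3.4 mol% | 4.0 h |

    reagent + free catalyst ⇌ catalyst intermediate A (K1 = 18 M⁻¹, k1 = 76 M⁻¹ min⁻¹)
    catalyst intermediate A → released group + catalyst intermediate B (k2 = 0.70 min⁻¹)
    catalyst intermediate B ⇌ catalyst intermediate C (K3 = 2.2, k3 = 16 min⁻¹)
    substrate + catalyst intermediate C → catalyst intermediate D (k4 = 11 M⁻¹ min⁻¹)
    catalyst intermediate D → free catalyst + product (k5 = 0.27 min⁻¹)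
    2 reagent → homo dimer (k6 = 0.026 M⁻¹ min⁻¹)
    precatalyst → free catalyst (k7 = 0.0013 min⁻¹)

* which of these there is most of at the end, counted by the substrate in it, north-west (catalyst intermediate D / product / substrate)
* which of these there is most of at the end, counted by the substrate in it, north-east (catalyst intermediate D / product / substrate)
* which of these there is most of at the end, counted by the substrate in it, south (catalyst intermediate D / product / substrate)
* final amount of the leader among these, as a percentage of the substrate charged, in north-west
* final amount of the leader among these, as a percentage of the substrate charged, in north-east
* final amount of the leader among these, as a percentage of the substrate charged, in south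

- where a step has two of a species, its rate is k times that concentration squared, and two are used at each turn
- run time (north-west): 4.0 h

Catalyst enters the round slowly: the release from precatalyst has a time constant of 769 min, longer than the run of 240 min. Summing the released fraction over the run gives a working time of 33.8 min, the time the full charge of catalyst would need to work to match it. Because that time constant is longer than the run, the released fraction grows about in step with time, so the working time lies late, with its centre near 160 min.

Reagent, charged at 0.285 M, is meanwhile lost to homo dimer with a first half-life of 67.5 min, shorter than the run. By that step, c(reagent) near the centre of the working time is about 0.0845 M.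

Catalyst intermediate A falls back at 4.22 min⁻¹, faster than it goes on at 0.70 min⁻¹, so the first step can be held at balance, with catalyst intermediate A and free catalyst in the ratio 1.52. That pair then costs 2.37 min per turn. Catalyst intermediate C also falls back faster than it goes on, so the pair of catalyst intermediates B and C, taken at balance too, costs 0.441 min. Catalyst intermediate D costs 3.70 min, the longest stay, which makes it the resting state of the round.

One turn therefore takes 6.51 min. Working time divided by turn time gives 5.20, the turns made per unit of catalyst charged. Multiplied by the loading, this gives the product as a share of the substrate charged.

This reckoning leaves substrate at 89.6% in north-west, 86.5% in north-east and 82.3% in south, where it still exceeds the product. The next run should therefore take the south loading, the largest on offer, and should expect substrate to remain the leader.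

The forecast also names substrate as the leader in each flask, at 89.9% in north-west, 87% in north-east and 83.4% in south, with substrate “decreasing roughly in step with catalyst loading”. Its figures for substrate are higher than this reckoning's in each flask.

In the simulation substrate leads, at 90.1% in north-west, 87.2% in north-east and 83.6% in south. In north-west at 4.00 h, homo dimer holds 0.210 M of reagent against 0.0299 M of released group, 7.01 times as much, while 73.2% of the catalyst still stands as precatalyst. The turn count gives 10.4% of product in north-west, where the flask holds 9.67%, and 26.0% in a neighbour flask like north-west but charged with 5 mol% of precatalyst, which holds 22.6%.

The constants belong to no real substance; what happens was integrated by code.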